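## Retrosynthetic overview

1. Target 24 → removal of the tert-butyl group from the C2 oxygen, then cross-metathesis at the enoate C=C: methacrylate quinone 18 + (R)-3-methylidenehept-6-en-2-ol 22 (from (R)-but-3-yn-2-ol 19 by copper-catalysed carbomagnesiation).
2. Quinone ring B of 18 (C1–C2–C3–C4–C4a–C8a, the only ring formed in the route) → 4-hydroxy-4-phenylcyclobutenone 14 by thermal 4π ring opening and 6π ring closure, which makes the bond from carbonyl carbon C1 (the one next to the oxygenated C2) to arene carbon C8a.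
3. Cyclobutenone 14 → di-tert-butyl squarate 4 + phenyllithium 5 + the alkyllithium from iodide 3: phenyl first, alkyl second, then 1,3-carbonyl transposition, so that phenyl sits on the ring carbon next to the alkyl-bearing carbon and the ketone next to C–OtBu.
4. Enabling feature: C1(=O)–C2(OH)=C3(alkyl)–C4(=O) of ring B is a squaric acid C4O3 unit in which C1 and C4 can be bonded to each other, and benzo ring A is unsubstituted, i.e. a plain phenyl on C4 with two equivalent ortho carbons, so a ketene at C1 can close onto C8a without any regiochemical question.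

Key step: step 7

Assumption: di-tert-butyl squarate 4 is taken as a purchasable compound; it should undergo the same 1,2-additions as the dimethyl and diisopropyl esters, and its tert-butyl groups leave as isobutene under mild acid.

## Route

Step 1
Reactants: 1 2,2-dimethylpropane-1,3-diol
Product: 2 3-[(tert-butyldimethylsilyl)oxy]-2,2-dimethylpropan-1-ol
Conditions: NaH (1.0 equiv), THF, 0 °C to rt; then TBSCl (1.0 equiv), rt
Reagents that add atoms: tert-butyldimethylsilyl chloride, CC(C)(C)[Si](C)(C)Cl
Why: Monosilylation of a symmetrical diol through its sparingly soluble monosodium alkoxide (McDougal protocol, Williamson-type O-silylation) should stop cleanly at the mono-ether; no stereocentre is involved.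

Step 2
Reactants: 2 3-[(tert-butyldimethylsilyl)oxy]-2,2-dimethylpropan-1-ol
Product: 3 tert-butyl(3-iodo-2,2-dimethylpropoxy)dimethylsilane
Conditions: I2, PPh3, imidazole, toluene, 80 °C
Reagents that add atoms: iodine, II
Why: Appel-type iodination (Garegg–Samuelsson conditions) via an alkoxyphosphonium iodide is one of the few substitutions that proceeds at a neopentyl carbon on heating, and the imidazole buffer protects the silyl ether.

Step 3
Reactants: 4 di-tert-butyl squarate; 5 phenyllithium
Product: 7 2,3-di-tert-butoxy-4-phenyl-4-[(trimethylsilyl)oxy]cyclobut-2-en-1-one, via lithium alkoxide 6 (not isolated)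
Conditions: THF, −78 °C; then TMSCl, −78 to 0 °C
Reagents that add atoms: chlorotrimethylsilane, C[Si](C)(C)Cl
Why: 1,2-Addition of an aryllithium to one of the two equivalent ketone carbonyls of a squarate ester (first stage of the Moore–Liebeskind cyclobutenone synthesis) should stop at monoaddition because the remaining carbonyl is a deactivated vinylogous ester, and in situ O-silylation blocks the tertiary alkoxide for the next step; the new quaternary centre is racemic and is destroyed in step 7.

Step 4
Reactants: 3 tert-butyl(3-iodo-2,2-dimethylpropoxy)dimethylsilane; 7 2,3-di-tert-butoxy-4-phenyl-4-[(trimethylsilyl)oxy]cyclobut-2-en-1-one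
Product: 11 2-tert-butoxy-3-{3-[(tert-butyldimethylsilyl)oxy]-2,2-dimethylpropyl}-4-phenyl-4-[(trimethylsilyl)oxy]cyclobut-2-en-1-one, via alkyllithium 8 (not isolated), via lithium alkoxide 9 (not isolated), via trifluoroacetate 10 (not isolated)
Conditions: 3, t-BuLi (2.1 equiv), Et2O/pentane, −78 °C; then 7, THF, −78 °C; then (CF3CO)2O, −78 °C; aq. NaHCO3
Reagents that add atoms: none
Why: Iodine–lithium exchange (Bailey conditions) gives a primary alkyllithium without β-hydrogens that should add 1,2 to the only carbonyl of 7, and trifluoroacetylation of the resulting alkoxide triggers ionisation to an alkoxy-stabilised allyl cation that collapses by loss of the tert-butyl cation from the distal oxygen (1,3-carbonyl transposition of a vinylogous ester, as in the squarate-to-semisquarate conversion), so the alkyl group ends next to the phenyl-bearing carbon and the new ketone next to C–OtBu.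

Step 5
Reactants: 11 2-tert-butoxy-3-{3-[(tert-butyldimethylsilyl)oxy]-2,2-dimethylpropyl}-4-phenyl-4-[(trimethylsilyl)oxy]cyclobut-2-en-1-one
Product: 12 2-tert-butoxy-4-hydroxy-3-(3-hydroxy-2,2-dimethylpropyl)-4-phenylcyclobut-2-en-1-one
Conditions: TBAF, AcOH (1:1), THF, 0 °C to rt
Reagents that add atoms: none
Why: Fluoride-mediated cleavage of both silyl ethers, buffered with acetic acid so that the cyclobutenol is never present as a free alkoxide (which would ring-open prematurely) and the acid-labile tert-butyl enol ether is untouched.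

Step 6
Reactants: 12 2-tert-butoxy-4-hydroxy-3-(3-hydroxy-2,2-dimethylpropyl)-4-phenylcyclobut-2-en-1-one; 13 methacryloyl chloride
Product: 14 3-(2-tert-butoxy-4-hydroxy-3-oxo-4-phenylcyclobut-1-en-1-yl)-2,2-dimethylpropyl 2-methylprop-2-enoate
Conditions: pyridine, DMAP (cat.), CH2Cl2, 0 °C
Reagents that add atoms: none
Why: Chemoselective O-acylation of the primary alcohol with an acid chloride under pyridine/DMAP catalysis should leave the tertiary, benzylic, α-keto hydroxyl untouched because it is far too hindered at 0 °C.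

Step 7
Reactants: 14 3-(2-tert-butoxy-4-hydroxy-3-oxo-4-phenylcyclobut-1-en-1-yl)-2,2-dimethylpropyl 2-methylprop-2-enoate
Product: 18 3-(3-tert-butoxy-1,4-dioxo-1,4-dihydronaphthalen-2-yl)-2,2-dimethylpropyl 2-methylprop-2-enoate, via dienylketene 15 (not isolated), via dienone 16 (not isolated), via hydroquinone 17 (not isolated)
Conditions: p-xylene (0.02 M, degassed), 138 °C; then Ag2O, rt
Reagents that add atoms: none
Why: Heating should effect conrotatory 4π-electrocyclic opening of the cyclobutenone C1–C4 bond, the donor 4-hydroxyl rotating outward (torquoselectivity) so that the phenyl group of dienylketene 15 points toward the ketene carbon. Disrotatory 6π-electrocyclisation across the ketene C=C, the enol C=C and one aromatic C=C then closes the six-membered quinone ring by joining the ketene carbon, whose only carbon neighbour is the tert-butoxy-bearing carbon, to an ortho carbon of the phenyl ring, giving dienone 16. Tautomerisation rearomatises 16 to hydroquinone 17 and Ag2O dehydrogenates it to quinone 18; the closest known reaction type is the Moore rearrangement of 4-aryl-4-hydroxycyclobutenones. No stereocentre survives, since the carbinol centre of 14 becomes sp2 and the ring-fusion CH of 16 is lost on aromatisation. The step needs outward rotation of the hydroxyl (inward rotation would lead to lactonisation to a furanone), secured by its donor character, and ring closure ahead of bimolecular ketene capture or methacrylate polymerisation, secured by high dilution and the proximity of the aryl ring; the two ortho carbons of the unsubstituted phenyl are equivalent, and which carbonyl ends next to C–O is fixed by the substitution pattern built in steps 3 and 4.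

Step 8
Reactants: 19 (R)-but-3-yn-2-ol; 20 but-3-enylmagnesium bromide
Product: 22 (R)-3-methylidenehept-6-en-2-ol, via magnesium chelate 21 (not isolated)
Conditions: 20 (3 equiv), CuI (10 mol%), Et2O/THF, 0 °C to reflux; then aq. NH4Cl
Reagents that add atoms: none
Why: Copper-catalysed anti-carbomagnesiation of a propargylic alkoxide (Duboudin–Jousseaume reaction) should deliver the butenyl group to the alkyne carbon next to the carbinol through a five-membered vinylmagnesium chelate whose protonolysis gives the 2-substituted allylic alcohol; the (R) centre comes unchanged from 19 because no bond to it is made or broken.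

Step 9
Reactants: 18 3-(3-tert-butoxy-1,4-dioxo-1,4-dihydronaphthalen-2-yl)-2,2-dimethylpropyl 2-methylprop-2-enoate; 22 (R)-3-methylidenehept-6-en-2-ol
Product: 23 3-(3-tert-butoxy-1,4-dioxo-1,4-dihydronaphthalen-2-yl)-2,2-dimethylpropyl (2E,7R)-7-hydroxy-2-methyl-6-methylideneoct-2-enoate
Conditions: 22 (3 equiv), second-generation Hoveyda–Grubbs catalyst RuCl2(H2IMes)(=CH-C6H4-2-OiPr) (10 mol%), CH2Cl2, 40 °C
Reagents that add atoms: none
Why: Olefin cross-metathesis between a monosubstituted alkene (homodimerising partner, in excess) and a methacrylate (non-homodimerising partner) should give the trisubstituted enoate under thermodynamic control with the ester trans to the chain, i.e. (E), while the hindered 1,1-disubstituted alkene beside the carbinol and the tetrasubstituted quinone C=C stay out of the reaction and the (R) centre is untouched.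

Step 10
Reactants: 23 3-(3-tert-butoxy-1,4-dioxo-1,4-dihydronaphthalen-2-yl)-2,2-dimethylpropyl (2E,7R)-7-hydroxy-2-methyl-6-methylideneoct-2-enoate
Product: 24 Rhinacanthin I
Conditions: CF3CO2H/CH2Cl2 (1:9), 0 °C; evaporation with toluene
Reagents that add atoms: none
Why: Acidolysis of a tert-butyl vinylogous ester (E1 loss of the tert-butyl cation as isobutene) should unveil the 2-hydroxy-1,4-naphthoquinone much faster than anything else reacts, the neopentyl enoate being inert and the short, cold exposure leaving the secondary allylic alcohol and its (R) configuration intact.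

## Compound list

1 | 2,2-dimethylpropane-1,3-diol | OCC(C)(C)CO | starting material
2 | 3-[(tert-butyldimethylsilyl)oxy]-2,2-dimethylpropan-1-ol | CC(C)(CO)CO[Si](C)(C)C(C)(C)C | intermediate
3 | tert-butyl(3-iodo-2,2-dimethylpropoxy)dimethylsilane | CC(C)(CI)CO[Si](C)(C)C(C)(C)C | intermediate
4 | di-tert-butyl squarate (3,4-di-tert-butoxycyclobut-3-ene-1,2-dione) | CC(C)(C)OC1=C(OC(C)(C)C)C(=O)C1=O | starting material
5 | phenyllithium | [Li]c1ccccc1 | starting material
6 | lithium 2,3-di-tert-butoxy-4-oxo-1-phenylcyclobut-2-en-1-olate (racemic) | [Li+].[O-]C1(c2ccccc2)C(OC(C)(C)C)=C(OC(C)(C)C)C1=O | intermediate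
7 | 2,3-di-tert-butoxy-4-phenyl-4-[(trimethylsilyl)oxy]cyclobut-2-en-1-one (racemic) | CC(C)(C)OC1=C(OC(C)(C)C)C(O[Si](C)(C)C)(c2ccccc2)C1=O | intermediate
8 | {3-[(tert-butyldimethylsilyl)oxy]-2,2-dimethylpropyl}lithium | [Li]CC(C)(C)CO[Si](C)(C)C(C)(C)C | intermediate
9 | lithium 2,3-di-tert-butoxy-1-{3-[(tert-butyldimethylsilyl)oxy]-2,2-dimethylpropyl}-4-phenyl-4-[(trimethylsilyl)oxy]cyclobut-2-en-1-olate (diastereomer mixture) | [Li+].[O-]C1(CC(C)(C)CO[Si](C)(C)C(C)(C)C)C(OC(C)(C)C)=C(OC(C)(C)C)C1(O[Si](C)(C)C)c1ccccc1 | intermediate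
10 | 2,3-di-tert-butoxy-1-{3-[(tert-butyldimethylsilyl)oxy]-2,2-dimethylpropyl}-4-phenyl-4-[(trimethylsilyl)oxy]cyclobut-2-en-1-yl trifluoroacetate | O=C(OC1(CC(C)(C)CO[Si](C)(C)C(C)(C)C)C(OC(C)(C)C)=C(OC(C)(C)C)C1(O[Si](C)(C)C)c1ccccc1)C(F)(F)F | intermediate
11 | 2-tert-butoxy-3-{3-[(tert-butyldimethylsilyl)oxy]-2,2-dimethylpropyl}-4-phenyl-4-[(trimethylsilyl)oxy]cyclobut-2-en-1-one (racemic) | CC(C)(C)OC1=C(CC(C)(C)CO[Si](C)(C)C(C)(C)C)C(O[Si](C)(C)C)(c2ccccc2)C1=O | intermediate
12 | 2-tert-butoxy-4-hydroxy-3-(3-hydroxy-2,2-dimethylpropyl)-4-phenylcyclobut-2-en-1-one (racemic) | CC(C)(C)OC1=C(CC(C)(C)CO)C(O)(c2ccccc2)C1=O | intermediate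
13 | methacryloyl chloride | C=C(C)C(Cl)=O | starting material
14 | 3-(2-tert-butoxy-4-hydroxy-3-oxo-4-phenylcyclobut-1-en-1-yl)-2,2-dimethylpropyl 2-methylprop-2-enoate (racemic) | C=C(C)C(=O)OCC(C)(C)CC1=C(OC(C)(C)C)C(=O)C1(O)c1ccccc1 | intermediate
15 | 3-[(1E)-3-tert-butoxy-1-hydroxy-4-oxo-1-phenylbuta-1,3-dien-2-yl]-2,2-dimethylpropyl 2-methylprop-2-enoate (dienylketene, phenyl cis to the ketene-bearing carbon) | O=C=C(OC(C)(C)C)/C(CC(C)(C)COC(=O)C(C)=C)=C(/O)c1ccccc1 | intermediate
16 | 3-(3-tert-butoxy-1-hydroxy-4-oxo-4,4a-dihydronaphthalen-2-yl)-2,2-dimethylpropyl 2-methylprop-2-enoate (racemic dienone) | O=C1C(OC(C)(C)C)=C(CC(C)(C)COC(=O)C(C)=C)C(O)=C2C=CC=CC12 | intermediate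
17 | 3-(3-tert-butoxy-1,4-dihydroxynaphthalen-2-yl)-2,2-dimethylpropyl 2-methylprop-2-enoate | C=C(C)C(=O)OCC(C)(C)Cc1c(OC(C)(C)C)c(O)c2ccccc2c1O | intermediate
18 | 3-(3-tert-butoxy-1,4-dioxo-1,4-dihydronaphthalen-2-yl)-2,2-dimethylpropyl 2-methylprop-2-enoate | C=C(C)C(=O)OCC(C)(C)CC1=C(OC(C)(C)C)C(=O)c2ccccc2C1=O | intermediate
19 | (R)-but-3-yn-2-ol | C#C[C@@H](C)O | starting material
20 | but-3-enylmagnesium bromide | C=CCC[Mg]Br | starting material
21 | (R)-4-(but-3-en-1-yl)-5-methyl-2,5-dihydro-1,2-oxamagnesole (vinylmagnesium alkoxide chelate, solvation omitted) | C=CCCC1=C[Mg]O[C@@H]1C | intermediate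
22 | (R)-3-methylidenehept-6-en-2-ol | C=CCCC(=C)[C@@H](C)O | intermediate
23 | 3-(3-tert-butoxy-1,4-dioxo-1,4-dihydronaphthalen-2-yl)-2,2-dimethylpropyl (2E,7R)-7-hydroxy-2-methyl-6-methylideneoct-2-enoate | C=C(CC/C=C(\C)C(=O)OCC(C)(C)CC1=C(OC(C)(C)C)C(=O)c2ccccc2C1=O)[C@@H](C)O | intermediate
24 | Rhinacanthin I, 3-(3-hydroxy-1,4-dioxo-1,4-dihydronaphthalen-2-yl)-2,2-dimethylpropyl (2E,7R)-7-hydroxy-2-methyl-6-methylideneoct-2-enoate | C=C(CC/C=C(\C)C(=O)OCC(C)(C)CC1=C(O)C(=O)c2ccccc2C1=O)[C@@H](C)O | target

## Step count and risks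

Total steps: 10. Longest linear sequence: 8 steps (1, 2, 4, 5, 6, 7, 9, 10).

Steps most likely to fail:

**Step 4.** The β-quaternary alkyllithium may add only sluggishly to the hindered, deactivated carbonyl of 7, and the acid-triggered transposition may strip both tert-butyl groups or the silyl ether. Fallback, setting out from 3 and 4 and returning at 12: alkyllithium 8 is added to squarate 4 itself and the adduct is treated with (CF3CO)2O to give the semisquarate 3-tert-butoxy-4-{3-[(tert-butyldimethylsilyl)oxy]-2,2-dimethylpropyl}cyclobut-3-ene-1,2-dione F1. Phenyl is then delivered to the vinylogous-ester carbonyl of F1 (the one next to the alkyl-bearing carbon) as the organoytterbium reagent from phenyllithium 5 and Yb(OTf)3. This reagent combination is reported to reverse the usual site of addition to such diones, though that is cited from memory and should be checked. It should give 2-tert-butoxy-3-{3-[(tert-butyldimethylsilyl)oxy]-2,2-dimethylpropyl}-4-hydroxy-4-phenylcyclobut-2-en-1-one F2, and buffered fluoride desilylation as in step 5 then gives 12.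

**Step 9.** The electron-poor 1,1-disubstituted methacrylate, here the limiting partner, may turn over too slowly, so that homodimerisation of 22, alkene migration and catalyst decay (possibly by binding to the quinone) outrun productive cross-metathesis. Fallback, setting out from 22 and 12 and returning at 24; the metathesis is moved to a quinone-free stage with the methacrylate in excess and the union is made by esterification:
- 22 is silylated (TBSCl, imidazole) to (R)-tert-butyldimethyl[(3-methylidenehept-6-en-2-yl)oxy]silane F3.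
- Cross-metathesis of F3 with a large excess of methyl methacrylate gives methyl (2E,7R)-7-[(tert-butyldimethylsilyl)oxy]-2-methyl-6-methylideneoct-2-enoate F4.
- LiOH hydrolysis gives (2E,7R)-7-[(tert-butyldimethylsilyl)oxy]-2-methyl-6-methylideneoct-2-enoic acid F5.
- Carbodiimide esterification (EDC·HCl, DMAP cat.) of the primary hydroxyl of diol 12 with F5 gives 3-(2-tert-butoxy-4-hydroxy-3-oxo-4-phenylcyclobut-1-en-1-yl)-2,2-dimethylpropyl (2E,7R)-7-[(tert-butyldimethylsilyl)oxy]-2-methyl-6-methylideneoct-2-enoate F6, two diastereomers that converge.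
- Thermolysis and Ag2O oxidation as in step 7 give 3-(3-tert-butoxy-1,4-dioxo-1,4-dihydronaphthalen-2-yl)-2,2-dimethylpropyl (2E,7R)-7-[(tert-butyldimethylsilyl)oxy]-2-methyl-6-methylideneoct-2-enoate F7.
- Aqueous CF3CO2H in CH2Cl2 removes both the tert-butyl and the silyl group to give 24.

**Step 10.** Acid-induced ionisation, trifluoroacetylation or alkene migration at the 2-methylidene carbinol may compete with cleavage of the tert-butyl group. Fallback, setting out from 18 and returning at 24: the tert-butyl group is removed before the sensitive alcohol is present, by CF3CO2H/CH2Cl2 treatment of 18, giving 3-(3-hydroxy-1,4-dioxo-1,4-dihydronaphthalen-2-yl)-2,2-dimethylpropyl 2-methylprop-2-enoate F8. Cross-metathesis of F8 with 22 under the conditions of step 9 then gives 24 directly under neutral conditions.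

## Further compounds

F1 | step 4 | 3-tert-butoxy-4-{3-[(tert-butyldimethylsilyl)oxy]-2,2-dimethylpropyl}cyclobut-3-ene-1,2-dione | CC(C)(C)OC1=C(CC(C)(C)CO[Si](C)(C)C(C)(C)C)C(=O)C1=O
F2 | step 4 | 2-tert-butoxy-3-{3-[(tert-butyldimethylsilyl)oxy]-2,2-dimethylpropyl}-4-hydroxy-4-phenylcyclobut-2-en-1-one | CC(C)(C)OC1=C(CC(C)(C)CO[Si](C)(C)C(C)(C)C)C(O)(c2ccccc2)C1=O
F3 | step 9 | (R)-tert-butyldimethyl[(3-methylidenehept-6-en-2-yl)oxy]silane | C=CCCC(=C)[C@@H](C)O[Si](C)(C)C(C)(C)C
F4 | step 9 | methyl (2E,7R)-7-[(tert-butyldimethylsilyl)oxy]-2-methyl-6-methylideneoct-2-enoate | C=C(CC/C=C(\C)C(=O)OC)[C@@H](C)O[Si](C)(C)C(C)(C)C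
F5 | step 9 | (2E,7R)-7-[(tert-butyldimethylsilyl)oxy]-2-methyl-6-methylideneoct-2-enoic acid | C=C(CC/C=C(\C)C(=O)O)[C@@H](C)O[Si](C)(C)C(C)(C)C
F6 | step 9 | 3-(2-tert-butoxy-4-hydroxy-3-oxo-4-phenylcyclobut-1-en-1-yl)-2,2-dimethylpropyl (2E,7R)-7-[(tert-butyldimethylsilyl)oxy]-2-methyl-6-methylideneoct-2-enoate | C=C(CC/C=C(\C)C(=O)OCC(C)(C)CC1=C(OC(C)(C)C)C(=O)C1(O)c1ccccc1)[C@@H](C)O[Si](C)(C)C(C)(C)C
F7 | step 9 | 3-(3-tert-butoxy-1,4-dioxo-1,4-dihydronaphthalen-2-yl)-2,2-dimethylpropyl (2E,7R)-7-[(tert-butyldimethylsilyl)oxy]-2-methyl-6-methylideneoct-2-enoate | C=C(CC/C=C(\C)C(=O)OCC(C)(C)CC1=C(OC(C)(C)C)C(=O)c2ccccc2C1=O)[C@@H](C)O[Si](C)(C)C(C)(C)C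
F8 | step 10 | 3-(3-hydroxy-1,4-dioxo-1,4-dihydronaphthalen-2-yl)-2,2-dimethylpropyl 2-methylprop-2-enoate | C=C(C)C(=O)OCC(C)(C)CC1=C(O)C(=O)c2ccccc2C1=O
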